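(The runs were generated by integration from invented constants; the scatter is artificial.)

At 0 °C, in the red run, 58 % of the starting material is left after 40.0 s, and 34 % of the charge stands as target. Coupling partner is in excess there, so the loss is reckoned as pseudo-first-order: equal intervals multiply the fraction left by the same factor. The quantity to carry is the target share, the target present divided by the starting material reacted, which the red run reads as 81.0 %.

| flask | starting material | coupling partner | protic impurity | temperature | remark | time |
|---|---|---|---|---|---|---|
| green | 2.5 mM | 20 mM | 1.5 mM | −25 °C | run made earlier |  |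
| red | 3.8 mM | 20 mM | 1.5 mM | 0 °C | run made earlier |  |
| violet | 5 mM | 20 mM | 0.75 mM | −25 °C | run made earlier |  |
| Sunday's | 5.0 mM | 20.0 mM | 1.50 mM | −20 °C |  | 2.0 min |
| Wednesday's | 5.0 mM | 20.0 mM | 1.50 mM | 0 °C |  | 2.0 min |
| Friday's | 5.0 mM | 20.0 mM | 1.50 mM | 20 °C |  | 2.0 min |

- green (time / s: target / %, starting material / %): 20.0: 1, 97; 40.0: 8, 95; 60.0: 2, 92; 80.0: 8, 88; 90.0: 9, 86; 120: 13, 85
- red (time / s: target / %, starting material / %): 10.0: 15, 88; 15.0: 17, 83; 20.0: 20, 72; 30.0: 25, 67; 40.0: 34, 58
- violet (time / s: target / %, starting material / %): 25.0: 5, 99; 50.0: 6, 95; 80.0: 9, 87; 90.0: 15, 88; 120: 12, 83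

(readings scatter by 2 percentage points)

* the flask with the highest amount of target, in percent of the starting material charged ("all alike" if they lie within 1.5 percentage points) (Sunday's / Wednesday's / Friday's / all alike)
* final target, as a percentage of the starting material charged, in Sunday's
* final target, as a percentage of the starting material charged, in Wednesday's
* final target, as a percentage of the starting material charged, in Friday's



By this reckoning, Wednesday's, at the same temperature and partner charge, keeps 19.5 % of its starting material after 2.0 min and reaches 65.2 % of target. Friday's, if its whole charge reacts, holds 81.0 %, more than Wednesday's.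

The forecast, holding that “the target is the main product”, names Friday's. It gives 20 % (15 % to 26 %) for Sunday's, 66 % (56 % to 76 %) for Wednesday's and 82 % (66 % to 95 %) for Friday's.

The flasks give 21.4 % in Sunday's, 53.1 % in Wednesday's and 28.4 % in Friday's, so Wednesday's holds the most target.

    starting material + target → side product (k = 4.37 L mol⁻¹ s⁻¹, Ea = 53.0 kJ mol⁻¹)
    starting material + coupling partner ⇌ target (K = 2330 L mol⁻¹, k = 2.68 L mol⁻¹ s⁻¹, Ea = 49.0 kJ mol⁻¹, ΔH = −60.0 kJ mol⁻¹)
    target ⇌ isomer of the product (K = 2.06, k = 0.0119 s⁻¹, Ea = 87.0 kJ mol⁻¹, ΔH = −8.00 kJ mol⁻¹)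
    starting material + protic impurity → quenched substrate (k = 4.88 L mol⁻¹ s⁻¹, Ea = 42.0 kJ mol⁻¹)
    (constants at 20 °C)

Wednesday's ends with 53.1 % of target and 81.8 % of its starting material reacted. In Wednesday's, target is made 6.45 times faster than it is used up at 0.579 min, but 2.11 times faster at 2.00 min. The red run's share applied to Wednesday's conversion gives 66.3 % of the charge as target, more than the 53.1 % that Wednesday's holds, and the target share of Wednesday's is 64.9 % against the red run's 81.0 %. The repeat of Wednesday's at −25 °C, with 18.5 % reacted, gets 15.0 % from the red run's share and holds 14.5 %.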